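## Structural features

The target is a coumarin (benzene ring A fused to the α-pyranone ring B) with a methoxy group on C8 and an oxidized geranyl chain on O7. The chain is numbered C1' (OCH2) to C8' (=CH2). It consists of the allyl aryl ether carbon C1', the (E)-trisubstituted olefin C2'=C3'(CH3), the methylene C4', two adjacent secondary carbinols C5' and C6', and an isopropenyl terminus C7'(CH3)=C8'H2. The only stereocenters are C5' and C6', both S, which is a threo 1,2-diol (syn in the zigzag drawing). Fragile groups are the lactone of ring B (opened by hydroxide, hydrides and organometallics; its C3=C4 bond photodimerizes under UV light), the allyl aryl ether (ionization, SN2', Claisen rearrangement on heating) and the allylic C6' alcohol (ionization in acid). The ring system needs no construction, so the real difficulty is the enantio- and diastereodefined threo diol beside a 1,1-disubstituted olefin, at the far end of a chain that holds a second olefin. The key step exploits the array C5'(OH)–C6'(OH)–C7'(CH3)=C8'H2. The unit C6'(O)–C7'=C8' is what a singlet-oxygen ene reaction leaves from a prenyl terminus C6'=C7'(CH3)2. The C5' hydroxyl is allylic to that olefin and faces a cis methyl group on C7', the arrangement in which a hydroxyl steers the oxidant to one face. Only C5' therefore has to be set by a catalyst.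

## Logic of the disconnections

In one sentence: 11 is made by a hydroxyl-directed singlet-oxygen ene reaction of 9, which already contains the whole skeleton and only the C5' stereocenter.

11 ⇒ 9 (through 10). The C6'–O bond is cut and the C7'=C8' double bond is moved back to C6'=C7', returning one hydrogen to C8'. This removes the C6' stereocenter, one oxygen and the sensitive allylic diol together, and leaves a precursor with one stereocenter and a plain prenyl terminus. The forward step must oxidize C6'=C7' and not C2'=C3', put oxygen on C6' while taking hydrogen from a methyl group, and add to the face that gives the threo (5'S,6'S) arrangement. The first product 10 must be reduced before it can cleave.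

9 ⇒ 7 + 8. The O7–C1' bond is cut. This releases the intact ring system as 8 and the chain as 7, so all carbon–carbon chemistry is done without the lactone present. The forward step must activate the primary allylic hydroxyl of 7 beside its secondary allylic hydroxyl, substitute at C1' without allylic transposition, and avoid any base that opens ring B.

7 ⇒ 6. No skeletal bond is cut. C1' is taken back to the ester oxidation level, because an ester at C1' makes the next disconnection possible. The forward step is a 1,2-reduction of a conjugated ester in the presence of a free hydroxyl.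

6 ⇒ 3 + 4. The C4'–C5' bond is cut at the stereocenter. The ten-carbon chain falls into two five-carbon units of commodity origin, and the (2'E) olefin and the C5' carbinol both arise in the bond-forming event. The forward step must react 3 at its γ-carbon and not its α-carbon, give E geometry, and attack the Si face of the β,β-disubstituted enal 4 under catalyst control.

3 ⇒ 1 (through 2). The O–Si bond is cut. The forward step needs deprotonation of 1 at a γ-methyl group and silylation on oxygen.

## Other disconnections considered

Alternative 1: This is the plan that comes to mind first. The cut is O7–C1' as the last construction, with both C–O bonds of the diol made by osmylation. Sharpless asymmetric dihydroxylation (K2OsO2(OH)4, (DHQ)2PHAL, K3Fe(CN)6) of the silyl-protected trienol A1 at its (5E) olefin would give the (S,S)-diol A2. Acetonide formation, desilylation and bromination would give the allylic bromide A3, which alkylates 8 (Williamson) before acid frees the diol. The chosen plan is preferred for three reasons.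
- A1 holds three olefins, and the osmylation must pick the (E)-disubstituted C5'=C6' bond over the 1,1-disubstituted C7'=C8' bond of the same conjugated diene and over C2'=C3'.
- A1 needs its own C–C bond formations.
- The diol exists before the ether bond is made, so it must be masked and unmasked. The plan comes to about nine steps, four of them protecting-group operations, against five steps and none here.

Alternative 2: The cut is C5'–C6', with both carbinols set in one C–C bond formation. Asymmetric γ-alkoxyallylboration of the β,γ-unsaturated aldehyde A4 with a (Z)-3-alkoxy-2-methylallyl boron reagent bearing isopinocampheyl ligands would give the mono-protected threo diol A5. Removal of the methoxymethyl group would then give 11. The chosen plan is preferred on these grounds.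
- The C4' hydrogens of A4 lie between the formyl group and C3'=C2'. Enolization moves the olefin into conjugation or expels the phenoxide of 8 by vinylogous β-elimination, and the basic ate-complex conditions of the boron reagent invite this.
- The 2-methyl-substituted reagent is more hindered at the reacting carbon than the parent reagents on which the high selectivities rest.
- The borinate has to be released next to the lactone, and an acetal has to be cleaved by acid next to an ionizable allylic alcohol.
- The chosen plan makes the same two centers with one catalyst-controlled and one substrate-controlled step and never carries an enolizable aldehyde.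

Alternative 3: The cut is C6'–C7'. Chelation-controlled addition of isopropenylmagnesium bromide to the (S)-α-alkoxy aldehyde A6 would give the syn adduct A7. Desilylation, etherification with 8 and acetal cleavage would follow. The chosen plan is preferred on these grounds.
- The Grignard reagent is incompatible with ring B, so the addition must be done on a chain fragment. This forces protection of O1' and O5' and later discrimination among three hydroxyls.
- The C5' center of A6 has to come from a separate asymmetric step and sits α to a formyl group, where it can epimerize.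
- The balance between chelate and Felkin addition for an sp2 Grignard reagent and a methoxymethyl ether is not dependable.
- The count is about ten steps.

Key step: step 5

Assumption: 7-hydroxy-8-methoxycoumarin 8 is taken as a purchasable building block, as are 1 and 4.

## Steps

Step 1
Reactants: 1 ethyl 3-methylbut-2-enoate
Product: 3 tert-butyl[(1-ethoxy-3-methylbuta-1,3-dien-1-yl)oxy]dimethylsilane, via lithium dienolate 2 (not isolated)
Conditions: LiN(i-Pr)2 (1.1 equiv, commercial solution), THF, −78 °C; then t-BuMe2SiCl (1.2 equiv), DMPU, −78 °C to rt
Reagents that add atoms: lithium diisopropylamide, [Li+].CC(C)[N-]C(C)C (lithium, held in 2 only); tert-butyldimethylsilyl chloride, CC(C)(C)[Si](C)(C)Cl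
Why: Kinetic γ-deprotonation of the senecioate gives the extended dienolate 2, which the silyl chloride traps on oxygen (O-silylation of an ester dienolate). No stereocenter is formed, and the ketene-acetal geometry is irrelevant because C1 becomes the ester carbonyl again in step 2.

Step 2
Reactants: 3 tert-butyl[(1-ethoxy-3-methylbuta-1,3-dien-1-yl)oxy]dimethylsilane; 4 3-methylbut-2-enal
Product: 6 ethyl (2E,5S)-5-hydroxy-3,7-dimethylocta-2,6-dienoate, via trichlorosilyl ether 5 (not isolated)
Conditions: SiCl4 (1.1 equiv), chiral bisphosphoramide (two N,N'-dimethyl-1,1'-binaphthyl-2,2'-diamine P(=O) units joined through N-methyl nitrogens by a (CH2)5 tether, 5 mol %, enantiomer selected for Si-face addition), i-Pr2NEt (10 mol %), CH2Cl2, −78 °C; then sat. aq. NaHCO3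
Reagents that add atoms: silicon tetrachloride, Cl[Si](Cl)(Cl)Cl (SiCl3 group, held in 5 only)
Why: Catalytic enantioselective vinylogous Mukaiyama aldol addition under Lewis-base activation of SiCl4: the phosphoramide-bound trichlorosilyl cation activates 4, and 3 attacks through its unhindered γ-carbon in an open transition state, which forms C4–C5 and is expected to give the (2E)-enoate. The C5 stereocenter is set by the chiral silicon complex; addition to the Si face of 4 corresponds to (5S), and the sense is to be confirmed on 6 by Mosher ester analysis, the antipodal catalyst being equally accessible.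

Step 3
Reactants: 6 ethyl (2E,5S)-5-hydroxy-3,7-dimethylocta-2,6-dienoate
Product: 7 (2E,5S)-3,7-dimethylocta-2,6-diene-1,5-diol
Conditions: i-Bu2AlH (3.3 equiv), CH2Cl2, −78 to −20 °C; then aq. potassium sodium tartrate
Reagents that add atoms: none
Why: 1,2-Reduction of a conjugated ester by the aluminium hydride (the first equivalent is consumed by the C5 hydroxyl) gives the allylic alcohol. Neither olefin nor the C5 stereocenter is touched.

Step 4
Reactants: 7 (2E,5S)-3,7-dimethylocta-2,6-diene-1,5-diol; 8 7-hydroxy-8-methoxy-2H-chromen-2-one
Product: 9 7-{[(2E,5S)-5-hydroxy-3,7-dimethylocta-2,6-dien-1-yl]oxy}-8-methoxy-2H-chromen-2-one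
Conditions: PPh3 (1.1 equiv), diisopropyl azodicarboxylate (1.1 equiv, added slowly), THF, 0 °C to rt
Reagents that add atoms: none
Why: Mitsunobu etherification: the acidic 7-hydroxyl of 8 (vinylogous to the lactone carbonyl) protonates the betaine and displaces the oxyphosphonium of the primary allylic C1 hydroxyl by SN2, so the (2E) geometry is kept. The hindered secondary C5 hydroxyl is activated far more slowly, and the neutral conditions spare ring B.

Step 5
Reactants: 9 7-{[(2E,5S)-5-hydroxy-3,7-dimethylocta-2,6-dien-1-yl]oxy}-8-methoxy-2H-chromen-2-one
Product: 11 7-{[(2E,5S,6S)-5,6-dihydroxy-3,7-dimethylocta-2,7-dien-1-yl]oxy}-8-methoxy-2H-chromen-2-one, via allylic hydroperoxide 10 (not isolated)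
Conditions: O2 (1 atm), 5,10,15,20-tetraphenylporphyrin (0.5 mol %), hν (λ > 500 nm), acid-free CH2Cl2 (0.02 M), −20 °C; then PPh3 (1.2 equiv), −20 °C to rt
Reagents that add atoms: dioxygen, O=O
Why: Schenck ene reaction of singlet oxygen with a chiral secondary allylic alcohol, followed by phosphine reduction of the hydroperoxide; this hydroxyl-directed variant is the closest known reaction type and is established for allylic alcohols whose olefin carries a cis substituent. Singlet oxygen made by energy transfer from the excited porphyrin attacks C6'=C7' of 9 through a perepoxide-like transition state: the C6'–O bond forms, a hydrogen of a C7' methyl group passes suprafacially to the distal oxygen and the double bond moves to C7'=C8', which gives 10; no ring is closed. The new C6' stereocenter is controlled by C5': 1,3-allylic strain against the cis methyl group on C7' holds the C5'–H bond in the olefin plane, so the C5' hydroxyl stands over one face and hydrogen-bonds to the incoming, negatively polarized oxygen, and attack on that face gives the threo (5'S,6'S) isomer. The same conformation keeps C5'–H out of alignment for abstraction, so oxygen ends on C6' and the olefin at the chain terminus. The site selectivity needed between the two trisubstituted olefins rests on the electrophilic character of the oxidant: C2'=C3' is deactivated by the allylic aryloxy group on C1' and has no allylic hydroxyl, whereas C6'=C7' offers two methyl groups and the directing hydroxyl. Light above 500 nm is absorbed only by the porphyrin, so ring B is neither excited nor dimerized, and the dilute non-polar medium keeps other acceptors from taking the directing hydrogen bond. PPh3 then removes the terminal oxygen of 10 at low temperature with retention at C6', before Hock cleavage or allylic hydroperoxide rearrangement can set in.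

## Compound list

1 | ethyl 3-methylbut-2-enoate | CCOC(=O)C=C(C)C | starting material
2 | lithium 1-ethoxy-3-methylbuta-1,3-dien-1-olate | [Li+].[O-]C(OCC)=CC(C)=C | intermediate (not isolated)
3 | tert-butyl[(1-ethoxy-3-methylbuta-1,3-dien-1-yl)oxy]dimethylsilane (C1=C2 geometry not controlled and not relevant) | C=C(C)C=C(OCC)O[Si](C)(C)C(C)(C)C | intermediate
4 | 3-methylbut-2-enal | CC(C)=CC=O | starting material
5 | ethyl (2E,5S)-3,7-dimethyl-5-[(trichlorosilyl)oxy]octa-2,6-dienoate | CC(C)=C[C@@H](O[Si](Cl)(Cl)Cl)C/C(C)=C/C(=O)OCC | intermediate (not isolated)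
6 | ethyl (2E,5S)-5-hydroxy-3,7-dimethylocta-2,6-dienoate | CC(C)=C[C@@H](O)C/C(C)=C/C(=O)OCC | intermediate
7 | (2E,5S)-3,7-dimethylocta-2,6-diene-1,5-diol | CC(C)=C[C@@H](O)C/C(C)=C/CO | intermediate
8 | 7-hydroxy-8-methoxy-2H-chromen-2-one | COc1c(O)ccc2ccc(=O)oc12 | starting material
9 | 7-{[(2E,5S)-5-hydroxy-3,7-dimethylocta-2,6-dien-1-yl]oxy}-8-methoxy-2H-chromen-2-one | CC(C)=C[C@@H](O)C/C(C)=C/COc1ccc2ccc(=O)oc2c1OC | intermediate
10 | 7-{[(2E,5S,6S)-6-hydroperoxy-5-hydroxy-3,7-dimethylocta-2,7-dien-1-yl]oxy}-8-methoxy-2H-chromen-2-one | C=C(C)[C@H](OO)[C@@H](O)C/C(C)=C/COc1ccc2ccc(=O)oc2c1OC | intermediate (not isolated)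
11 | 7-{[(2E,5S,6S)-5,6-dihydroxy-3,7-dimethylocta-2,7-dien-1-yl]oxy}-8-methoxy-2H-chromen-2-one | C=C(C)[C@H](O)[C@@H](O)C/C(C)=C/COc1ccc2ccc(=O)oc2c1OC | target

## Step count and least certain steps

Total step count: 5. Longest linear sequence: 5 steps (1 → 3 → 6 → 7 → 9 → 11); 4 and 8 enter as purchased materials.

Step 5 (key step). The most likely failure is insufficient discrimination between the two trisubstituted olefins, because the preference for C6'=C7' rests on electronic deactivation of C2'=C3' and not on a blocked site. Threo selectivity could also erode if the directing hydrogen bond is taken by other acceptors (the lactone carbonyl of a second molecule, moisture), and acid traces could ionize the allylic C5' alcohol. The fallback moves the ene reaction to the ester stage, where C2=C3 is a conjugated ester and inert to the electrophilic oxidant; it sets out from 6 and returns at 11.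
- Photooxygenation of 6 under the conditions of step 5 should give ethyl (2E,5S,6S)-6-hydroperoxy-5-hydroxy-3,7-dimethylocta-2,7-dienoate F1, which PPh3 reduces in the same flask to ethyl (2E,5S,6S)-5,6-dihydroxy-3,7-dimethylocta-2,7-dienoate F2.
- 2,2-Dimethoxypropane with pyridinium p-toluenesulfonate converts it into the acetonide ethyl (2E)-4-[(4S,5S)-2,2-dimethyl-5-(prop-1-en-2-yl)-1,3-dioxolan-4-yl]-3-methylbut-2-enoate F3.
- i-Bu2AlH reduces this to (2E)-4-[(4S,5S)-2,2-dimethyl-5-(prop-1-en-2-yl)-1,3-dioxolan-4-yl]-3-methylbut-2-en-1-ol F4.
- Mitsunobu coupling with 8 gives 7-{[(2E)-4-[(4S,5S)-2,2-dimethyl-5-(prop-1-en-2-yl)-1,3-dioxolan-4-yl]-3-methylbut-2-en-1-yl]oxy}-8-methoxy-2H-chromen-2-one F5, and aqueous acetic acid at 40 °C releases 11.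

Step 2. The most likely failures are low enantioselectivity or the wrong sense of induction with the β,β-disubstituted enal, since the face preference of this catalyst class is assumed and not derived for this aldehyde. Partial α-attack and partial loss of the (2E) geometry are further risks. The fallback replaces catalyst control in the C–C bond formation by a reduction of predictable sense; it sets out from 3 and 4 and returns at 6.
- A TiCl4-promoted vinylogous Mukaiyama aldol addition (CH2Cl2, −78 °C) gives racemic ethyl (2E)-5-hydroxy-3,7-dimethylocta-2,6-dienoate F6.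
- MnO2 oxidizes the allylic alcohol to ethyl (2E)-3,7-dimethyl-5-oxoocta-2,6-dienoate F7, which is used at once because its C4 hydrogens are acidic.
- Corey–Bakshi–Shibata reduction with (R)-1-methyl-3,3-diphenyltetrahydro-1H,3H-pyrrolo[1,2-c][1,3,2]oxazaborole and catecholborane in toluene at −78 °C treats the alkenyl group as the large substituent and should give (5S)-6.

Step 4. The most likely failure is competing activation of the secondary allylic hydroxyl (elimination, allylic transposition or double etherification), or substitution with allylic shift at C3'. The fallback is a silyl-protection detour; it sets out from 6 and returns at 9.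
- t-BuMe2SiCl and imidazole give ethyl (2E,5S)-5-[(tert-butyldimethylsilyl)oxy]-3,7-dimethylocta-2,6-dienoate F8.
- i-Bu2AlH gives (2E,5S)-5-[(tert-butyldimethylsilyl)oxy]-3,7-dimethylocta-2,6-dien-1-ol F9.
- Mitsunobu coupling with 8 gives 7-{[(2E,5S)-5-[(tert-butyldimethylsilyl)oxy]-3,7-dimethylocta-2,6-dien-1-yl]oxy}-8-methoxy-2H-chromen-2-one F10.
- n-Bu4NF buffered with acetic acid in THF removes the silyl group to give 9.

## Further compounds

F1 | step 5 | ethyl (2E,5S,6S)-6-hydroperoxy-5-hydroxy-3,7-dimethylocta-2,7-dienoate | C=C(C)[C@H](OO)[C@@H](O)C/C(C)=C/C(=O)OCC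
F2 | step 5 | ethyl (2E,5S,6S)-5,6-dihydroxy-3,7-dimethylocta-2,7-dienoate | C=C(C)[C@H](O)[C@@H](O)C/C(C)=C/C(=O)OCC
F3 | step 5 | ethyl (2E)-4-[(4S,5S)-2,2-dimethyl-5-(prop-1-en-2-yl)-1,3-dioxolan-4-yl]-3-methylbut-2-enoate | C=C(C)[C@@H]1OC(C)(C)O[C@H]1C/C(C)=C/C(=O)OCC
F4 | step 5 | (2E)-4-[(4S,5S)-2,2-dimethyl-5-(prop-1-en-2-yl)-1,3-dioxolan-4-yl]-3-methylbut-2-en-1-ol | C=C(C)[C@@H]1OC(C)(C)O[C@H]1C/C(C)=C/CO
F5 | step 5 | 7-{[(2E)-4-[(4S,5S)-2,2-dimethyl-5-(prop-1-en-2-yl)-1,3-dioxolan-4-yl]-3-methylbut-2-en-1-yl]oxy}-8-methoxy-2H-chromen-2-one | C=C(C)[C@@H]1OC(C)(C)O[C@H]1C/C(C)=C/COc1ccc2ccc(=O)oc2c1OC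
F6 | step 2 | ethyl (2E)-5-hydroxy-3,7-dimethylocta-2,6-dienoate (racemic) | CC(C)=CC(O)C/C(C)=C/C(=O)OCC
F7 | step 2 | ethyl (2E)-3,7-dimethyl-5-oxoocta-2,6-dienoate | CC(C)=CC(=O)C/C(C)=C/C(=O)OCC
F8 | step 4 | ethyl (2E,5S)-5-[(tert-butyldimethylsilyl)oxy]-3,7-dimethylocta-2,6-dienoate | CC(C)=C[C@@H](O[Si](C)(C)C(C)(C)C)C/C(C)=C/C(=O)OCC
F9 | step 4 | (2E,5S)-5-[(tert-butyldimethylsilyl)oxy]-3,7-dimethylocta-2,6-dien-1-ol | CC(C)=C[C@@H](O[Si](C)(C)C(C)(C)C)C/C(C)=C/CO
F10 | step 4 | 7-{[(2E,5S)-5-[(tert-butyldimethylsilyl)oxy]-3,7-dimethylocta-2,6-dien-1-yl]oxy}-8-methoxy-2H-chromen-2-one | CC(C)=C[C@@H](O[Si](C)(C)C(C)(C)C)C/C(C)=C/COc1ccc2ccc(=O)oc2c1OC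
A1 | alternative 1 | tert-butyl{[(2E,5E)-3,7-dimethylocta-2,5,7-trien-1-yl]oxy}diphenylsilane | C=C(C)/C=C/C/C(C)=C/CO[Si](c1ccccc1)(c1ccccc1)C(C)(C)C
A2 | alternative 1 | (3S,4S,6E)-8-[(tert-butyldiphenylsilyl)oxy]-2,6-dimethylocta-1,6-diene-3,4-diol | C=C(C)[C@H](O)[C@@H](O)C/C(C)=C/CO[Si](c1ccccc1)(c1ccccc1)C(C)(C)C
A3 | alternative 1 | (4S,5S)-4-[(2E)-4-bromo-2-methylbut-2-en-1-yl]-2,2-dimethyl-5-(prop-1-en-2-yl)-1,3-dioxolane | C=C(C)[C@@H]1OC(C)(C)O[C@H]1C/C(C)=C/CBr
A4 | alternative 2 | (3E)-5-[(8-methoxy-2-oxo-2H-chromen-7-yl)oxy]-3-methylpent-3-enal | O=CC/C(C)=C/COc1ccc2ccc(=O)oc2c1OC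
A5 | alternative 2 | 7-{[(2E,5S,6S)-5-hydroxy-6-(methoxymethoxy)-3,7-dimethylocta-2,7-dien-1-yl]oxy}-8-methoxy-2H-chromen-2-one | C=C(C)[C@H](OCOC)[C@@H](O)C/C(C)=C/COc1ccc2ccc(=O)oc2c1OC
A6 | alternative 3 | (2S,4E)-6-[(tert-butyldiphenylsilyl)oxy]-2-(methoxymethoxy)-4-methylhex-4-enal | O=C[C@@H](OCOC)C/C(C)=C/CO[Si](c1ccccc1)(c1ccccc1)C(C)(C)C
A7 | alternative 3 | (3S,4S,6E)-8-[(tert-butyldiphenylsilyl)oxy]-4-(methoxymethoxy)-2,6-dimethylocta-1,6-dien-3-ol | C=C(C)[C@H](O)[C@@H](OCOC)C/C(C)=C/CO[Si](c1ccccc1)(c1ccccc1)C(C)(C)C
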